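Two questions wait on this bench, and both turn on one number.

| setting | Friday's | Wednesday's | Monday's | Thursday's | Sunday's |
|---|---|---|---|---|---|
| left-handed substrate | 0.20 M | 0.20 M | 0.20 M | 0.20 M | 0.20 M |
| solid reagent | 2.00 equiv | 2.00 equiv | 2.00 equiv | 2.00 equiv | 2.00 equiv |
| precatalyst | 0.08 mol% | 0.2 mol% | 0.6 mol% | 2 mol% | 6 mol% |
| right-handed substrate | 0.20 M | 0.20 M | 0.20 M | 0.20 M | 0.20 M |
| time | 80 s | 80 s | 80 s | 80 s | 80 s |

    partner + precatalyst → catalyst + spent reagent (k1 = 0.069 /M/s)
    partner → decomposition product (k2 = 5.4 × 10⁻⁵ /s)
    partner + catalyst + left-handed substrate → catalyst + left-handed product (k3 = 21 /M²/s)
    partner + catalyst + right-handed substrate → catalyst + right-handed product (k4 = 0.39 /M²/s)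
    solid reagent ⇌ partner, rate k5*(cs5 - [partner]) while solid is left; crystals form when [partner] > cs5 (cs5 = 0.16 M, k5 = 0.019 /s)

- excess of left-handed product over right-handed product at the end for Friday's, Wednesday's, Monday's, Thursday's, Sunday's, in this order
- how that number moves from the first to the last of them (rises, then falls / rises all the way / falls all the way / hardly changes / falls, then rises)

- catalyst is single-handed; left-handed substrate and right-handed substrate are mirror images of each other, charged as a racemate, each of them at the stated concentration
- solid, in amounts per volume of the solution: solid reagent
- at the start none of the solid reagent is in solution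
- an excess is the difference of the two amounts in percent of their sum
- "hardly changes" means that all values lie within two and a half points (for a concentration: within two and a half percent of the largest)
- run time (Friday's): 80 s

**In the flask.** You take over a racemic substrate, solid reagent still undissolved, and precatalyst that partner must first turn into catalyst. Do not add precatalyst to mend the excess: no loading appears at the fork below.

**The fork.** Follow one molecule of substrate as it meets catalyst and partner. Both stand in each of the two product steps, so they cancel, and the product forms left-handed or right-handed as k3 times c(left-handed substrate) against k4 times c(right-handed substrate). The selectivity factor s, the ratio k3/k4, is 53.8, so the constant for left-handed substrate is far larger than the one for right-handed substrate. A fresh racemate therefore gives an excess of (s−1)/(s+1), 96.4%. Later, the fraction of right-handed substrate left equals the fraction of left-handed substrate left, raised to the power 1/s.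

**By the clock.** Partner climbs towards 0.16 M at 0.019 /s. Counted as otherwise untouched, its concentration summed over 80 s is 6.22 M·s, so about a third of the precatalyst is activated by then. Summing catalyst times partner likewise, Sunday's, the heaviest loading, keeps 74.6% of its left-handed substrate. The rule then gives 99.5% of its right-handed substrate and an excess of 95.8%. My row thus runs from near 96.4% to that value and hardly changes.

**The forecast.** It gives 96.3%, 96.3%, 96.25%, 96%, 95.6%, so hardly changes, holding that “the whole row stays within about one point”. For Sunday's it prints 95.6% where I reckoned 95.8%.

**The outcome.** The row is 96.3%, 96.3%, 96.3%, 96.2%, 95.9%, so hardly changes. Sunday's ended with 80% of its left-handed substrate left. Through s, that gives 99.6% of the right-handed substrate and an excess of 95.9%. Thursday's kept 91% of its left-handed substrate, so the same s gives 99.8% of the right-handed substrate and an excess of 96.2%; that flask ended at 96.2%.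

The rate constants were set for the occasion; the result is computed.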